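Ring A is closed last, onto a ring-B cyclohexanone (labdane numbering). The feature exploited is the 1,3-relationship of the quaternary carbons C4 and C10 across C5: each can be the α-carbon of a carbonyl group, C4 of the C18 ester and C10 of a temporary C9 ketone. The precursor is therefore a monocyclic silyl enol ether/ester whose only fixed stereocentre is C5, set by asymmetric catalysis. In one flask its C10 enolate is alkylated by 1-chloro-3-iodopropane and the C4 ester enolate then closes ring A, so C5 relays both quaternary centres. The leftover C9 enolate is trapped as the enol triflate, the handle for the side chain (C13 from the chiral pool) and the C8 methylene.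

Key step: step 3

Assumption: the catalyst enantiomer in step 2 is the one that gives the (1S) adduct; the propanoate α-carbon (C4) of 4, 6 and 7 is an inconsequential epimer mixture because it is re-enolised in step 3.

Step 1
Reactants: 1 methyl propanoate
Product: 2 1-methoxy-1-(trimethylsilyloxy)prop-1-ene (mixture of geometric isomers)
Conditions: LDA, THF, −78 °C; Me3SiCl, −78 → 23 °C; distillation
Reagents that add atoms: chlorotrimethylsilane, C[Si](C)(C)Cl
Why: Kinetic ester enolate formation and O-silylation should give the silyl ketene acetal, whose geometry is irrelevant because C4 is re-enolised later.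

Step 2
Reactants: 2 1-methoxy-1-(trimethylsilyloxy)prop-1-ene; 3 2-methylcyclohex-2-en-1-one
Product: 4 methyl 2-[(1S)-2-methyl-3-(trimethylsilyloxy)cyclohex-2-en-1-yl]propanoate
Conditions: 3,3-diphenyl-1-(2-methylphenyl)tetrahydro-1H,3H-pyrrolo[1,2-c][1,3,2]oxazaborole·HNTf2 (20 mol %; the antipode that gives the (1S) adduct), Ph3PO (25 mol %), toluene, −20 °C; non-aqueous work-up, used crude
Reagents that add atoms: none
Why: Catalytic enantioselective Mukaiyama–Michael addition, in which the chiral oxazaborolidinium ion activates the enone and shields one face of the β-carbon (C5), and silyl transfer should deliver the tetrasubstituted C9=C10 silyl enol ether regiospecifically.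

Step 3
Reactants: 4 methyl 2-[(1S)-2-methyl-3-(trimethylsilyloxy)cyclohex-2-en-1-yl]propanoate; 5 1-chloro-3-iodopropane
Product: 10 methyl (1R,4aS,8aR)-1,4a-dimethyl-5-(trifluoromethanesulfonyloxy)-1,2,3,4,4a,7,8,8a-octahydronaphthalene-1-carboxylate, via potassium enolate 6 (not isolated), via chloropropyl ketone 7 (not isolated), via dilithium bis-enolate 8 (not isolated), via bicyclic lithium enolate 9 (not isolated)
Conditions: KOtBu (1.05 equiv), THF, −40 °C; 5 (1.2 equiv), −40 → 0 °C; LDA (2.3 equiv), THF/DMPU, −78 → 23 °C; PhNTf2 (1.5 equiv), 0 → 23 °C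
Reagents that add atoms: N-phenylbis(trifluoromethanesulfonimide), O=S(=O)(N(c1ccccc1)S(=O)(=O)C(F)(F)F)C(F)(F)F
Why: tert-Butoxide cleaves the O–Si bond of 4 to the regiodefined tetrasubstituted enolate 6, which is alkylated at C10 by the iodide end of 5 (C1–C10 bond); LDA then converts ketone 7 into the ketone/ester bis-enolate 8, whose ester enolate displaces chloride (C3–C4 bond), and the surviving C9 enolate 9 is O-triflated. The closest known reaction type is the annulation of a bis-enolate by a 1,3-dihalide through sequential inter- and intramolecular enolate alkylation, with terminal enolate triflation. Ring A closes in the 6-exo-tet mode through a chair that is trans-fused to ring B. At C10 the C5 substituent sits pseudo-axial in the enolate to avoid A(1,2) strain with the C10 methyl, so the iodide should enter axially on the opposite face, placing C1 trans to C4 and the C20 methyl β. At C4, A(1,3) strain holds the ester enolate with C5–H eclipsing the C4=C(OMe)OLi bond and the tether allows attack only from the C10 side, so the C18 ester carbon should become equatorial (α) and the C19 methyl axial (β). The step needs C- over O-alkylation and iodide over chloride in the first event (soft iodide, tetrasubstituted enolate) and ester-enolate C-alkylation over O-alkylation or α′-bridging by the ketone enolate in the second, which the lithium counter-ion, the higher nucleophilicity of the ester enolate and the chair 6-exo closure should secure.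

Step 4
Reactants: 11 methyl hydrogen (R)-3-methylglutarate [(3R)-5-methoxy-3-methyl-5-oxopentanoic acid]
Product: 12 methyl (3R)-5-hydroxy-3-methylpentanoate
Conditions: BH3·SMe2, THF, 0 → 23 °C; aqueous work-up, used without delay
Reagents that add atoms: none
Why: Borane should reduce the carboxylic acid chemoselectively beside the methyl ester, leaving the C13 stereocentre untouched.

Step 5
Reactants: 12 methyl (3R)-5-hydroxy-3-methylpentanoate
Product: 13 methyl (3S)-5-iodo-3-methylpentanoate
Conditions: I2, PPh3, imidazole, CH2Cl2, 0 °C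
Reagents that add atoms: iodine, II
Why: Appel iodination of the primary alcohol, with the descriptor changing only through the priority rules.

Step 6
Reactants: 10 methyl (1R,4aS,8aR)-1,4a-dimethyl-5-(trifluoromethanesulfonyloxy)-1,2,3,4,4a,7,8,8a-octahydronaphthalene-1-carboxylate; 13 methyl (3S)-5-iodo-3-methylpentanoate
Product: 15 methyl (1R,4aS,8aR)-5-[(3R)-5-methoxy-3-methyl-5-oxopentyl]-1,4a-dimethyl-1,2,3,4,4a,7,8,8a-octahydronaphthalene-1-carboxylate, via alkylzinc iodide 14 (not isolated)
Conditions: 13, Zn dust, LiCl, THF, 40 °C; then 10, PdCl2[1,1′-bis(diphenylphosphino)ferrocene] (5 mol %), THF/NMP, 60 °C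
Reagents that add atoms: none
Why: Negishi coupling, in which zinc insertion gives an ester-tolerant primary alkylzinc that should couple with the enol triflate to form the C9–C11 bond while the bidentate ligand suppresses β-hydride elimination.

Step 7
Reactants: 15 methyl (1R,4aS,8aR)-5-[(3R)-5-methoxy-3-methyl-5-oxopentyl]-1,4a-dimethyl-1,2,3,4,4a,7,8,8a-octahydronaphthalene-1-carboxylate
Product: 16 methyl (1R,4aS,5R,6R,8aR)-6-hydroxy-5-[(3R)-5-methoxy-3-methyl-5-oxopentyl]-1,4a-dimethyldecahydronaphthalene-1-carboxylate (8α-OH, 9α-H)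
Conditions: BH3·THF, THF, 0 → 23 °C; 30 % H2O2, 3 M aq. NaOAc, 0 → 23 °C
Reagents that add atoms: hydrogen peroxide, OO
Why: Syn hydroboration–oxidation should place boron at the less substituted C8 and hydrogen at C9 from the α-face, opposite the axial C10 methyl, which sets the 9α-H configuration (and C9 remains correctable after step 8, the equatorial side chain being favoured α to the ketone).

Step 8
Reactants: 16 methyl (1R,4aS,5R,6R,8aR)-6-hydroxy-5-[(3R)-5-methoxy-3-methyl-5-oxopentyl]-1,4a-dimethyldecahydronaphthalene-1-carboxylate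
Product: 17 methyl (1R,4aS,5R,8aR)-5-[(3R)-5-methoxy-3-methyl-5-oxopentyl]-1,4a-dimethyl-6-oxodecahydronaphthalene-1-carboxylate
Conditions: DMP [1,1,1-tris(acetyloxy)-1,1-dihydro-1,2-benziodoxol-3(1H)-one], NaHCO3, CH2Cl2, 0 → 23 °C
Reagents that add atoms: none
Why: Buffered periodinane oxidation of the secondary alcohol should give the C8 ketone with the equatorial 9β side chain, the thermodynamically preferred epimer.

Step 9
Reactants: 17 methyl (1R,4aS,5R,8aR)-5-[(3R)-5-methoxy-3-methyl-5-oxopentyl]-1,4a-dimethyl-6-oxodecahydronaphthalene-1-carboxylate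
Product: 18 methyl (1R,4aR,5S,8aR)-5-[(3R)-5-methoxy-3-methyl-5-oxopentyl]-1,4a-dimethyl-6-methylidenedecahydronaphthalene-1-carboxylate
Conditions: Ph3PCH3Br, KOtBu, THF, 0 → 50 °C
Reagents that add atoms: methyltriphenylphosphonium bromide, C[P+](c1ccccc1)(c1ccccc1)c1ccccc1.[Br-]
Why: Wittig methylenation of the C8 ketone, in which the non-stabilised ylide should leave both methyl esters and the equatorial C9 configuration untouched.

Step 10
Reactants: 18 methyl (1R,4aR,5S,8aR)-5-[(3R)-5-methoxy-3-methyl-5-oxopentyl]-1,4a-dimethyl-6-methylidenedecahydronaphthalene-1-carboxylate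
Product: 19 (3R)-5-[(1S,4aR,5R,8aR)-5-(methoxycarbonyl)-5,8a-dimethyl-2-methylidenedecahydronaphthalen-1-yl]-3-methylpentanoic acid (target)
Conditions: LiOH·H2O, THF/MeOH/H2O, 23 °C; then 1 M HCl, 0 °C, to pH 4
Reagents that add atoms: lithium hydroxide, [Li+].[OH-]
Why: Saponification should cleave only the unhindered C15 ester, because the tertiary, neopentyl C18 ester is inert under these conditions.

Compound list
1 | methyl propanoate | CCC(=O)OC | starting material
2 | 1-methoxy-1-(trimethylsilyloxy)prop-1-ene (mixture of geometric isomers) | CC=C(OC)O[Si](C)(C)C | intermediate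
3 | 2-methylcyclohex-2-en-1-one | CC1=CCCCC1=O | starting material
4 | methyl 2-[(1S)-2-methyl-3-(trimethylsilyloxy)cyclohex-2-en-1-yl]propanoate (epimer mixture at the propanoate α-carbon) | C[Si](C)(C)OC1=C(C)[C@H](C(C)C(=O)OC)CCC1 | intermediate
5 | 1-chloro-3-iodopropane | ClCCCI | starting material
6 | potassium (3S)-3-(1-methoxy-1-oxopropan-2-yl)-2-methylcyclohex-1-en-1-olate | [K+].[O-]C1=C(C)[C@H](C(C)C(=O)OC)CCC1 | intermediate (not isolated)
7 | methyl 2-[(1S,2S)-2-(3-chloropropyl)-2-methyl-3-oxocyclohexyl]propanoate (chloropropyl trans to the propanoate group) | O=C1CCC[C@@H](C(C)C(=O)OC)[C@]1(C)CCCCl | intermediate (not isolated)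
8 | dilithium bis-enolate of 7 (ketone enolate C8=C9–OLi and ester enolate C4=C(OMe)OLi) | [Li+].[Li+].[O-]C1=CCC[C@@H](C(C)=C([O-])OC)[C@]1(C)CCCCl | intermediate (not isolated)
9 | lithium enolate of methyl (1R,4aS,8aR)-1,4a-dimethyl-5-oxodecahydronaphthalene-1-carboxylate (trans-fused, CO2Me α, both methyls β) | [Li+].[O-]C1=CCC[C@@H]2[C@]1(C)CCC[C@@]2(C)C(=O)OC | intermediate (not isolated)
10 | methyl (1R,4aS,8aR)-1,4a-dimethyl-5-(trifluoromethanesulfonyloxy)-1,2,3,4,4a,7,8,8a-octahydronaphthalene-1-carboxylate | O=S(=O)(OC1=CCC[C@@H]2[C@]1(C)CCC[C@@]2(C)C(=O)OC)C(F)(F)F | intermediate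
11 | methyl hydrogen (R)-3-methylglutarate [(3R)-5-methoxy-3-methyl-5-oxopentanoic acid] | OC(=O)C[C@@H](C)CC(=O)OC | starting material
12 | methyl (3R)-5-hydroxy-3-methylpentanoate | OCC[C@@H](C)CC(=O)OC | intermediate
13 | methyl (3S)-5-iodo-3-methylpentanoate | ICC[C@@H](C)CC(=O)OC | intermediate
14 | iodo[(3S)-5-methoxy-3-methyl-5-oxopentyl]zinc | I[Zn]CC[C@@H](C)CC(=O)OC | intermediate (not isolated)
15 | methyl (1R,4aS,8aR)-5-[(3R)-5-methoxy-3-methyl-5-oxopentyl]-1,4a-dimethyl-1,2,3,4,4a,7,8,8a-octahydronaphthalene-1-carboxylate | C1(CC[C@@H](C)CC(=O)OC)=CCC[C@@H]2[C@]1(C)CCC[C@@]2(C)C(=O)OC | intermediate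
16 | methyl (1R,4aS,5R,6R,8aR)-6-hydroxy-5-[(3R)-5-methoxy-3-methyl-5-oxopentyl]-1,4a-dimethyldecahydronaphthalene-1-carboxylate | O[C@@H]1CC[C@@H]2[C@](C)(CCC[C@@]2(C)C(=O)OC)[C@H]1CC[C@@H](C)CC(=O)OC | intermediate
17 | methyl (1R,4aS,5R,8aR)-5-[(3R)-5-methoxy-3-methyl-5-oxopentyl]-1,4a-dimethyl-6-oxodecahydronaphthalene-1-carboxylate | O=C1CC[C@@H]2[C@](C)(CCC[C@@]2(C)C(=O)OC)[C@H]1CC[C@@H](C)CC(=O)OC | intermediate
18 | methyl (1R,4aR,5S,8aR)-5-[(3R)-5-methoxy-3-methyl-5-oxopentyl]-1,4a-dimethyl-6-methylidenedecahydronaphthalene-1-carboxylate | C=C1CC[C@@H]2[C@](C)(CCC[C@@]2(C)C(=O)OC)[C@H]1CC[C@@H](C)CC(=O)OC | intermediate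
19 | (3R)-5-[(1S,4aR,5R,8aR)-5-(methoxycarbonyl)-5,8a-dimethyl-2-methylidenedecahydronaphthalen-1-yl]-3-methylpentanoic acid | C=C1CC[C@@H]2[C@](C)(CCC[C@@]2(C)C(=O)OC)[C@H]1CC[C@@H](C)CC(=O)O | target

Total steps: 10. Longest linear sequence: 8 (steps 1, 2, 3, 6, 7, 8, 9, 10); steps 4 and 5 prepare the side-chain iodide.

Steps most likely to fail

Step 3. The ring-closing alkylation by the ester enolate may lose to O-alkylation or α′-C-alkylation by the ketone enolate held in the same molecule, and slow quaternisation at C10 may allow proton exchange that scrambles the enolate. The fallback sets out from 4 and masks the ketone so that only the ester can be enolised. Enolate 6 is generated and alkylated with 5 as above, but chloro ketone 7 is isolated and silylated (KN(SiMe3)2, Me3SiCl, THF, −78 °C) to methyl 2-[(1S,2S)-2-(3-chloropropyl)-2-methyl-3-(trimethylsilyloxy)cyclohex-3-en-1-yl]propanoate F1. LDA in THF/DMPU (−78 → 23 °C) should then close ring A through the ester enolate alone, giving methyl (1R,4aS,8aR)-1,4a-dimethyl-5-(trimethylsilyloxy)-1,2,3,4,4a,7,8,8a-octahydronaphthalene-1-carboxylate F2. CsF and PhNTf2 in DME convert this silyl enol ether into the triflate, and the route is rejoined at 10.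

Step 2. The α-methyl group of the enone may slow the conjugate addition and erode the facial discrimination by the catalyst, and the labile silyl enol ether may be lost on isolation. The fallback sets out from 2 and uses purchased cyclohex-2-en-1-one, a precedented acceptor for the same catalyst (enantiomer selected for the drawn adduct), to give methyl 2-[(1R)-3-(trimethylsilyloxy)cyclohex-2-en-1-yl]propanoate F3. Regiospecific enolate generation and methylation (KOtBu, THF, −40 °C; MeI) should give trans-configured methyl 2-[(1R,2S)-2-methyl-3-oxocyclohexyl]propanoate F4. Thermodynamic silylation (Me3SiCl, NaI, Et3N, MeCN) toward the more substituted enol ether returns to 4.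

Step 6. Oxidative addition and transmetalation at the enol triflate beside the quaternary C10 may be slow, so that β-hydride elimination or protonation of the alkylzinc takes over. The fallback sets out from 10 and 13 and avoids the preformed organometallic. A nickel-catalysed reductive cross-electrophile coupling (NiBr2(MeOCH2CH2OMe), 4,4′-di-tert-butyl-2,2′-bipyridine, Mn powder, DMA, 23 °C), in which the iodide enters as an alkyl radical, should join the two electrophiles directly and comes back to the route at 15.

Further compounds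
F1 | step 3 | methyl 2-[(1S,2S)-2-(3-chloropropyl)-2-methyl-3-(trimethylsilyloxy)cyclohex-3-en-1-yl]propanoate | C[Si](C)(C)OC1=CCC[C@@H](C(C)C(=O)OC)[C@]1(C)CCCCl
F2 | step 3 | methyl (1R,4aS,8aR)-1,4a-dimethyl-5-(trimethylsilyloxy)-1,2,3,4,4a,7,8,8a-octahydronaphthalene-1-carboxylate | C[Si](C)(C)OC1=CCC[C@@H]2[C@]1(C)CCC[C@@]2(C)C(=O)OC
F3 | step 2 | methyl 2-[(1R)-3-(trimethylsilyloxy)cyclohex-2-en-1-yl]propanoate | C[Si](C)(C)OC1=C[C@H](C(C)C(=O)OC)CCC1
F4 | step 2 | methyl 2-[(1R,2S)-2-methyl-3-oxocyclohexyl]propanoate | O=C1CCC[C@@H](C(C)C(=O)OC)[C@@H]1C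
F0 | step 6 | none | none
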